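**Target:** (2S)-8-prenylhomoeriodictyol, i.e. (2S)-5,7-dihydroxy-2-(4-hydroxy-3-methoxyphenyl)-8-(3-methylbut-2-en-1-yl)chroman-4-one. The single stereocentre (C2) is S.

**Assumption:** natural (2S)-(–)-homoeriodictyol (Eriodictyon/Yerba Santa grade) is bought as the single enantiomer; its ee is checked by chiral HPLC before use and upgraded by recrystallisation if needed.

**Retrosynthetic overview**
1. 6 ⇒ 3: disconnect C8–C1'' as a photochemical [1,3] O→C prenyl shift (photo-Claisen) of the 7-O-prenyl ether, run on its transient bis-TMS ether.
2. 3 ⇒ 1 + 2: disconnect O7–C1'' as a Mitsunobu etherification at the most acidic phenol.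
3. No ring is built: rings A, B and C and the C2 stereocentre come intact from 1; the A ring is functionalised at O7 first, then at C8.

**Step 1**
Reactants: 1 (2S)-homoeriodictyol; 2 prenol
Product: 3 (2S)-7-O-prenylhomoeriodictyol
Conditions: PPh3 (1.1 equiv), DIAD (1.1 equiv), THF, 0 °C → rt
Reagents that add atoms: prenol (2), CC(C)=CCO
Why: Mitsunobu etherification, in which only the 7-OH (vinylogous acid, pKa about 7–8) protonates the betaine quickly while the 4'-OH (pKa about 10) lags and the chelated 5-OH is inert, and whose neutral conditions avoid base-induced ring opening, so the C2 centre bought in 1 is untouched.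

**Step 2**
Reactants: 3 (2S)-7-O-prenylhomoeriodictyol
Product: 6 (2S)-8-prenylhomoeriodictyol, via bis-TMS prenyl ether 4 (not isolated), via tris-TMS 8-prenylflavanone 5 (not isolated)
Conditions: BSA (4 equiv), MeCN, 60 °C, 1 h; dilute to 5 mM, Ar-sparge, hν 310 nm (LED, FEP flow coil), 0 °C, to about 80% conversion; then MeOH, AcOH (cat.), rt
Reagents that add atoms: none
Why: Proposed new method: a transient-silylation-enabled photo-Claisen [1,3] O→C prenyl shift on a flavanone, in which TMS capping of the chelated 5-OH removes the excited-state proton transfer that otherwise deactivates 2-hydroxyaryl ketones, so that 310 nm excitation of the A-ring chromophore (B ring transparent) can homolyse the weakest bond, ArO7–CH2 (allylic, about 50 kcal/mol), to a caged aryloxyl/prenyl radical pair that recombines through its unhindered CH2 terminus at the ortho carbon C8 (C6 is screened by the 5-OSiMe3 group, which the peri carbonyl forces to point at C6 and which pushes the O7–CH2 bond to the C8 side), after which rearomatisation and silylation by excess BSA give 5 and methanolysis gives the target with C2 not involved and still S; the closest known reaction type is the photo-Claisen rearrangement of aryl allyl and aryl prenyl ethers (radical-pair [1,3] shift to ortho-prenylphenols), not yet shown on a flavanone or with a transient silyl group that switches off ESIPT and steers the regiochemistry.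

**Compound list**
1 | (2S)-homoeriodictyol, (2S)-5,7-dihydroxy-2-(4-hydroxy-3-methoxyphenyl)chroman-4-one | COc1cc([C@@H]2CC(=O)c3c(O)cc(O)cc3O2)ccc1O | starting material
2 | prenol, 3-methylbut-2-en-1-ol | CC(C)=CCO | starting material
3 | (2S)-7-O-prenylhomoeriodictyol, (2S)-5-hydroxy-2-(4-hydroxy-3-methoxyphenyl)-7-(3-methylbut-2-en-1-yloxy)chroman-4-one | COc1cc([C@@H]2CC(=O)c3c(O)cc(OCC=C(C)C)cc3O2)ccc1O | intermediate
4 | (2S)-2-[3-methoxy-4-(trimethylsilyloxy)phenyl]-7-(3-methylbut-2-en-1-yloxy)-5-(trimethylsilyloxy)chroman-4-one | COc1cc([C@@H]2CC(=O)c3c(O[Si](C)(C)C)cc(OCC=C(C)C)cc3O2)ccc1O[Si](C)(C)C | intermediate (not isolated)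
5 | (2S)-2-[3-methoxy-4-(trimethylsilyloxy)phenyl]-8-(3-methylbut-2-en-1-yl)-5,7-bis(trimethylsilyloxy)chroman-4-one | COc1cc([C@@H]2CC(=O)c3c(O[Si](C)(C)C)cc(O[Si](C)(C)C)c(CC=C(C)C)c3O2)ccc1O[Si](C)(C)C | intermediate (not isolated)
6 | (2S)-8-prenylhomoeriodictyol, (2S)-5,7-dihydroxy-2-(4-hydroxy-3-methoxyphenyl)-8-(3-methylbut-2-en-1-yl)chroman-4-one | COc1cc([C@@H]2CC(=O)c3c(O)cc(O)c(CC=C(C)C)c3O2)ccc1O | target

**Total step count:** 2. **Longest linear sequence:** 2.

**Steps most likely to fail** (the route has only two steps, so both are ranked)

1. Step 2 (the proposed new step). Four things can go wrong.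
 - Regiochemistry: recombination at C6 gives the 6-prenyl isomer. The C8 preference rests only on the steric and conformational argument above and is not predictable with confidence. The isomers are separable by reversed-phase chromatography and are told apart by HMBC (H-1'' to C7/C8/C8a).
 - Efficiency: fast intersystem crossing of the aryl ketone may give a triplet-born pair that escapes the cage. The result is deprenylation back to 1, which is recovered and recycled.
 - Enantiopurity: the excited A ring could also cleave the benzylic O1–C2 bond reversibly and erode the ee. That bond is held close to the aryl plane, which disfavours cleavage, but this is not a guarantee. Irradiation is therefore stopped at partial conversion and the ee is checked against 1.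
 - Over-irradiation of the product chromophore.

 Fallback (known chemistry; sets out from 1 and 2, returns at 6): Ac2O/pyridine at 0 °C acetylates the two non-chelated phenols and leaves the 5-OH, giving (2S)-7,4'-di-O-acetylhomoeriodictyol F1. A Mitsunobu reaction of F1 with prenol 2 (PPh3, DIAD, THF) puts the prenyl group on O5, giving (2S)-7,4'-di-O-acetyl-5-O-prenylhomoeriodictyol F2. Eu(fod)3 (10 mol %) in CHCl3 at 60 °C then drives the tandem Claisen–Cope (para-Claisen) rearrangement, O5 → C6 → C8, which fixes the regiochemistry and gives (2S)-7,4'-di-O-acetyl-8-prenylhomoeriodictyol F3. K2CO3 (cat.)/MeOH at 0 °C removes both acetates and delivers 6, with the ee checked after the acetylation and the deacetylation.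

2. Step 1. The risks are co-alkylation of the 4'-OH (bis-ether) and a difficult separation of 3 from Ph3PO. Fallback (sets out from 1, returns at 3): replace the redox condensation by an SN2 alkylation of the pre-formed mono-phenolate. With K2CO3 (1.0 equiv) and prenyl bromide (1.05 equiv) in acetone at rt, only the 7-phenolate exists at this stoichiometry and it is O-alkylated (Williamson) to 3 directly. The ee must be checked because base is present. No new compound arises (F0).

**Further compounds**
F1 | step 2 | (2S)-7,4'-di-O-acetylhomoeriodictyol | COc1cc([C@@H]2CC(=O)c3c(O)cc(OC(C)=O)cc3O2)ccc1OC(C)=O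
F2 | step 2 | (2S)-7,4'-di-O-acetyl-5-O-prenylhomoeriodictyol | COc1cc([C@@H]2CC(=O)c3c(OCC=C(C)C)cc(OC(C)=O)cc3O2)ccc1OC(C)=O
F3 | step 2 | (2S)-7,4'-di-O-acetyl-8-prenylhomoeriodictyol | COc1cc([C@@H]2CC(=O)c3c(O)cc(OC(C)=O)c(CC=C(C)C)c3O2)ccc1OC(C)=O
F0 | step 1 | none | none
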